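## Retrosynthetic overview

1. Target ⇒ nostoxanthin, the (2R,3R,2'R,3'R)-tetrol: the last step is one O-sulfation at one of the two symmetry-equivalent, unhindered 3-hydroxyls.
2. Nostoxanthin ⇒ C15 + C10 + C15: twofold Wittig reaction of the C10 trienedial with two identical dihydroxylated C15 phosphonium salts.
3. C15 salt ⇒ (2R,3R)-2,3-dihydroxy-β-ionone ⇒ methyl (2R,3R)-2,3-dihydroxy-β-cyclogeranate.
4. Ring formation: both cyclohexene rings are closed together, before any polyene exists, by a two-directional epoxide-initiated cation–olefin cyclization of one C2-symmetric, glycol-linked bis(epoxy-alcohol enoate). The linker is shed in the next step and the two ring units are re-united through the C10 dialdehyde.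
5. Bis(epoxy alcohol) ⇒ glycol bis(3-methylbut-2-enoate) + 2 × 3-methylbut-2-enal, by a twofold asymmetric vinylogous Mukaiyama aldol (sets C3, C3') and hydroxyl-directed threo epoxidation (sets C2, C2').

Assumption: the target is taken as the free hydrogen sulfate exactly as drawn (made as a salt, protonated last), the C10 dialdehyde 15 is counted as a purchasable bulk carotenoid intermediate, and positions are cited in carotenoid numbering (ring C1–C6, chain from C7).

## Route

Step 1
Reactants: 1 3-methylbut-2-enoic acid (2.2 equiv); 2 ethane-1,2-diol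
Product: 3 ethane-1,2-diyl bis(3-methylbut-2-enoate)
Conditions: TsOH·H2O (5 mol %), toluene, reflux, Dean–Stark
Reagents that add atoms: none
Why: Fischer esterification driven by azeotropic removal of water joins two senecioate units through a two-carbon linker, so that every later operation up to ring closure is done on both halves at once.

Step 2
Reactants: 3 ethane-1,2-diyl bis(3-methylbut-2-enoate)
Product: 4 1,2-bis({1-[tert-butyl(dimethyl)silyl]oxy-3-methylbuta-1,3-dien-1-yl}oxy)ethane
Conditions: LiN(iPr)2 (2.3 equiv), THF/DMPU, −78 °C; TBSCl (2.5 equiv), −78 °C → rt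
Reagents that add atoms: tert-butyl(chloro)dimethylsilane, `CC(C)(C)[Si](C)(C)Cl`
Why: kinetic γ-deprotonation of each senecioate arm gives the extended (vinylogous) ester enolate, and O-silylation fixes it as the vinylketene silyl acetal needed for a Mukaiyama-type addition (ketene-acetal geometry is not controlled and does not matter).

Step 3
Reactants: 4 bis(silyl dienol ether); 5 3-methylbut-2-enal (2.4 equiv)
Product: 6 ethane-1,2-diyl bis[(2E,5R)-5-hydroxy-3,7-dimethylocta-2,6-dienoate]
Conditions: SiCl4 (2.4 equiv), (R,R)-bis-phosphoramide from N,N'-dimethyl-1,1'-binaphthyl-2,2'-diamine (pentane-1,5-diyl-bridged, 5 mol %), iPr2NEt (cat.), CH2Cl2, −78 °C; aq. NaHCO3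
Reagents that add atoms: none
Why: catalytic enantioselective vinylogous Mukaiyama aldol addition under Lewis-base activation of SiCl4, in which the dienolate reacts only at its γ-carbon to give the E-enoate and Re-face attack on each enal sets the 5R carbinol centre (the future C3 and C3'); should the (R,R) catalyst deliver the opposite face, its enantiomer is used.

Step 4
Reactants: 6 bis(hydroxy dienoate)
Product: 7 ethane-1,2-diyl bis{(2E,5R)-5-[(2S)-3,3-dimethyloxiran-2-yl]-5-hydroxy-3-methylpent-2-enoate}
Conditions: mCPBA (2.3 equiv), NaHCO3, CH2Cl2, −10 °C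
Reagents that add atoms: 3-chloroperoxybenzoic acid, `OOC(=O)c1cccc(Cl)c1`
Why: hydroxyl-directed (Henbest) peracid epoxidation, in which A(1,3) strain from the cis-methyl of the trisubstituted olefin holds the carbinol C–H in the olefin plane so that hydrogen-bonded oxygen delivery gives the threo (5R,6S) epoxy alcohol (the future C2 and C2'), while the electron-poor enoates are not attacked.

Step 5
Reactants: 7 bis(epoxy-alcohol enoate)
Product: 8 ethane-1,2-diyl bis[(1R,4R,5R)-4,5-dihydroxy-2,6,6-trimethylcyclohex-2-ene-1-carboxylate]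
Conditions: MeAlCl2 (6 equiv), CH2Cl2, −78 → −40 °C; aq. NaHCO3, potassium sodium tartrate
Reagents that add atoms: none
Why: Proposed new method: a two-directional epoxide-initiated cation–olefin cyclization in which each free hydroxyl becomes a chloroaluminium alkoxide that chelates the neighbouring oxirane and ionizes its tertiary C–O bond, the enoate α-carbon then closing the six-membered ring through a chair transition state with the C2–O and C3–O bonds untouched (both oxygens equatorial, hence 2R,3R trans) and the cation ending by proton loss (some exocyclic-methylene isomer is expected and converges in step 6), so that both carbocycles form in one operation; the closest known chemistry is the Lewis-acid cyclization of epoxygeranyl and epoxyfarnesyl esters, including enoate-terminated farnesate cyclizations, and the hydroxyl-directed distal opening of 2,3-epoxy alcohols.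

Step 6
Reactants: 8 bis(cyclized ester)
Product: 9 methyl (4R,5R)-4,5-dihydroxy-2,6,6-trimethylcyclohex-1-ene-1-carboxylate (2 equiv)
Conditions: NaOMe (0.3 equiv), MeOH, 60 °C
Reagents that add atoms: methanol, `CO`
Why: methoxide-mediated prototropic isomerization through the ester dienolate moves the ring double bond into conjugation (tetrasubstituted α,β-unsaturated ester, as in the α- to β-cyclogeranate series) while transesterification releases the linker, the C6 stereocentre disappearing and C2 and C3 not being epimerizable.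

Step 7
Reactants: 9 methyl dihydroxy-β-cyclogeranate
Product: 10 (1R,2R)-4-(hydroxymethyl)-3,3,5-trimethylcyclohex-4-ene-1,2-diol
Conditions: iBu2AlH (5 equiv), CH2Cl2, −78 → 0 °C; aq. potassium sodium tartrate
Reagents that add atoms: none
Why: aluminium hydride 1,2-reduction of the hindered conjugated ester to the primary allylic alcohol, the two secondary hydroxyls being carried as aluminium alkoxides.

Step 8
Reactants: 10 ring triol
Product: 12 (3E)-4-[(4R,5R)-4,5-dihydroxy-2,6,6-trimethylcyclohex-1-en-1-yl]but-3-en-2-one, via dihydroxy-β-cyclocitral 11 (not isolated)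
Conditions: MnO2 (15 equiv), Ph3P=CHC(O)CH3 (1.5 equiv), toluene, 90 °C
Reagents that add atoms: 1-(triphenylphosphoranylidene)propan-2-one, `CC(=O)C=P(c1ccccc1)(c1ccccc1)c1ccccc1`
Why: tandem oxidation–Wittig olefination in which MnO2 oxidizes only the allylic primary alcohol and the aldehyde is trapped as it forms by the stabilized ylide to give the E-enone, under neutral conditions that avoid base-induced loss of the 3-hydroxyl.

Step 9
Reactants: 12 dihydroxy-β-ionone
Product: 13 (1R,2R)-4-[(1E)-3-hydroxy-3-methylpenta-1,4-dien-1-yl]-3,3,5-trimethylcyclohex-4-ene-1,2-diol (both carbinol epimers)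
Conditions: CH2=CHMgBr (4 equiv), THF, −30 → 0 °C; aq. NH4Cl
Reagents that add atoms: vinylmagnesium bromide, `C=C[Mg]Br`
Why: Grignard 1,2-addition to the ketone of the dienone (excess reagent covers the two hydroxyls) gives the tertiary bis-allylic alcohol as an epimer mixture that does not matter because the new centre is destroyed in step 10.

Step 10
Reactants: 13 vinyl carbinol
Product: 14 [(2E,4E)-5-[(4R,5R)-4,5-dihydroxy-2,6,6-trimethylcyclohex-1-en-1-yl]-3-methylpenta-2,4-dien-1-yl]triphenylphosphonium bromide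
Conditions: PPh3·HBr (1.05 equiv), MeOH, 0 °C → rt
Reagents that add atoms: triphenylphosphine hydrobromide, `[Br-].[PH+](c1ccccc1)(c1ccccc1)c1ccccc1`
Why: acid-mediated ionization of the tertiary allylic alcohol to the pentadienyl cation and capture by PPh3 at the primary terminus (allylic transposition) gives the E,E C15 Wittig salt, the non-allylic ring hydroxyls being inert as in the hydroxylated C15 salts used for other xanthophylls.

Step 11
Reactants: 14 C15 phosphonium bromide (2.1 equiv); 15 (2E,4E,6E)-2,7-dimethylocta-2,4,6-trienedial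
Product: 17 nostoxanthin [(2R,3R,2'R,3'R)-β,β-carotene-2,3,2',3'-tetrol], via 11Z-nostoxanthin 16 (not isolated)
Conditions: NaOMe (2.3 equiv), MeOH/CH2Cl2, 0 °C → rt; then EtOH, reflux
Reagents that add atoms: none
Why: twofold Wittig olefination of the C10 dialdehyde by the C15 ylide tolerates the free hydroxyls, and the 11Z isomers formed kinetically (16 is the representative mono-cis isomer) equilibrate thermally to the all-E polyene, which crystallizes.

Step 12
Reactants: 17 nostoxanthin
Product: 18 (2R,3R,2'R,3'R)-2,2',3'-trihydroxy-β,β-caroten-3-yl hydrogen sulfate (CNP0229621.3)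
Conditions: SO3·pyridine (1.1 equiv), pyridine, 0 °C; cold H+-form cation-exchange resin
Reagents that add atoms: sulfur trioxide–pyridine complex, `[O-]S(=O)(=O)[n+]1ccccc1`
Why: O-sulfation occurs at the unhindered secondary 3-hydroxyl and not at the neopentyl 2-hydroxyl next to the gem-dimethyl carbon, and because the two 3-hydroxyls are equivalent by C2 symmetry any single sulfation gives the target, so limiting reagent and separation by charge from recyclable tetrol and bis-sulfate deliver the mono-ester (about half per pass at best).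

## Compound list

1 | 3-methylbut-2-enoic acid | `CC(C)=CC(=O)O` | starting material
2 | ethane-1,2-diol | `OCCO` | starting material
3 | ethane-1,2-diyl bis(3-methylbut-2-enoate) | `CC(C)=CC(=O)OCCOC(=O)C=C(C)C` | intermediate
4 | 1,2-bis({1-[tert-butyl(dimethyl)silyl]oxy-3-methylbuta-1,3-dien-1-yl}oxy)ethane (ketene-acetal geometry not controlled) | `C=C(C)C=C(O[Si](C)(C)C(C)(C)C)OCCOC(O[Si](C)(C)C(C)(C)C)=CC(C)=C` | intermediate
5 | 3-methylbut-2-enal | `CC(C)=CC=O` | starting material
6 | ethane-1,2-diyl bis[(2E,5R)-5-hydroxy-3,7-dimethylocta-2,6-dienoate] | `CC(C)=C[C@H](O)C/C(C)=C/C(=O)OCCOC(=O)/C=C(\C)C[C@@H](O)C=C(C)C` | intermediate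
7 | ethane-1,2-diyl bis{(2E,5R)-5-[(2S)-3,3-dimethyloxiran-2-yl]-5-hydroxy-3-methylpent-2-enoate} | `CC1(C)O[C@H]1[C@H](O)C/C(C)=C/C(=O)OCCOC(=O)/C=C(\C)C[C@@H](O)[C@@H]1OC1(C)C` | intermediate
8 | ethane-1,2-diyl bis[(1R,4R,5R)-4,5-dihydroxy-2,6,6-trimethylcyclohex-2-ene-1-carboxylate] | `C(COC(=O)[C@@H]1C(C)=C[C@@H](O)[C@H](O)C1(C)C)OC(=O)[C@@H]1C(C)=C[C@@H](O)[C@H](O)C1(C)C` | intermediate
9 | methyl (4R,5R)-4,5-dihydroxy-2,6,6-trimethylcyclohex-1-ene-1-carboxylate | `COC(=O)C1=C(C)C[C@@H](O)[C@H](O)C1(C)C` | intermediate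
10 | (1R,2R)-4-(hydroxymethyl)-3,3,5-trimethylcyclohex-4-ene-1,2-diol | `OCC1=C(C)C[C@@H](O)[C@H](O)C1(C)C` | intermediate
11 | (4R,5R)-4,5-dihydroxy-2,6,6-trimethylcyclohex-1-ene-1-carbaldehyde (dihydroxy-β-cyclocitral) | `O=CC1=C(C)C[C@@H](O)[C@H](O)C1(C)C` | intermediate
12 | (3E)-4-[(4R,5R)-4,5-dihydroxy-2,6,6-trimethylcyclohex-1-en-1-yl]but-3-en-2-one | `CC(=O)/C=C/C1=C(C)C[C@@H](O)[C@H](O)C1(C)C` | intermediate
13 | (1R,2R)-4-[(1E)-3-hydroxy-3-methylpenta-1,4-dien-1-yl]-3,3,5-trimethylcyclohex-4-ene-1,2-diol (carbinol epimers) | `C=CC(C)(O)/C=C/C1=C(C)C[C@@H](O)[C@H](O)C1(C)C` | intermediate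
14 | [(2E,4E)-5-[(4R,5R)-4,5-dihydroxy-2,6,6-trimethylcyclohex-1-en-1-yl]-3-methylpenta-2,4-dien-1-yl]triphenylphosphonium bromide | `[Br-].C(/C=C(C)/C=C/C1=C(C)C[C@@H](O)[C@H](O)C1(C)C)[P+](c1ccccc1)(c1ccccc1)c1ccccc1` | intermediate
15 | (2E,4E,6E)-2,7-dimethylocta-2,4,6-trienedial | `O=C/C(C)=C/C=C/C=C(C)/C=O` | starting material
16 | (11Z)-nostoxanthin (representative of the Z isomers) | `CC1=C(\C=C\C(C)=C\C=C/C(C)=C/C=C/C=C(C)/C=C/C=C(C)/C=C/C2=C(C)C[C@@H](O)[C@H](O)C2(C)C)C(C)(C)[C@@H](O)[C@H](O)C1` | intermediate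
17 | nostoxanthin, (2R,3R,2'R,3'R)-β,β-carotene-2,3,2',3'-tetrol | `CC1=C(/C=C/C(C)=C/C=C/C(C)=C/C=C/C=C(C)/C=C/C=C(C)/C=C/C2=C(C)C[C@@H](O)[C@H](O)C2(C)C)C(C)(C)[C@@H](O)[C@H](O)C1` | intermediate
18 | (2R,3R,2'R,3'R)-2,2',3'-trihydroxy-β,β-caroten-3-yl hydrogen sulfate (CNP0229621.3) | `CC1=C(/C=C/C(C)=C/C=C/C(C)=C/C=C/C=C(C)/C=C/C=C(C)/C=C/C2=C(C)C[C@@H](OS(=O)(=O)O)[C@H](O)C2(C)C)C(C)(C)[C@@H](O)[C@H](O)C1` | target

## Step count and risks

Total step count: 12. Longest linear sequence: 12 (from 1 and 2 to 18; 5 and 15 enter as purchased materials).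

The three steps most likely to fail:

Step 5 (double cyclization of 7). The enoate is a weak π-nucleophile, so hydride shift of the opened oxirane to a ketone, or opening without ring closure, may win. The fallback sets out from 7 and returns at 11; it moves the ring closure to the alcohol oxidation level, where the attacking olefin is an ordinary trisubstituted allylic one. Reduction of 7 with iBu2AlH (CH2Cl2, −78 °C) gives (2E,5R)-5-[(2S)-3,3-dimethyloxiran-2-yl]-3-methylpent-2-ene-1,5-diol F1. 1,1'-Carbonyldiimidazole (0.5 equiv) joins two molecules through their primary allylic hydroxyls to bis{(2E,5R)-5-[(2S)-3,3-dimethyloxiran-2-yl]-5-hydroxy-3-methylpent-2-en-1-yl} carbonate F2. ZrCl4 (CH2Cl2, −78 °C) closes both rings of F2 in one operation, in the manner of epoxygeranyl esters, to the exocyclic-olefin product bis{[(1R,3R,4R)-3,4-dihydroxy-2,2-dimethyl-6-methylidenecyclohexyl]methyl} carbonate F3. K2CO3/MeOH frees (1R,2R,4R)-4-(hydroxymethyl)-3,3-dimethyl-5-methylidenecyclohexane-1,2-diol F4. TEMPO/PhI(OAc)2 oxidizes only the primary alcohol to (1R,3R,4R)-3,4-dihydroxy-2,2-dimethyl-6-methylidenecyclohexane-1-carbaldehyde F5, and DBU moves the double bond into conjugation to give 11, which is isolated and olefinated with the ylide of step 8 to 12.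

Step 6 (conjugation at the ester stage). Hindered β-cyclogeranate-type esters are twisted out of conjugation, so the equilibrium may not lie far enough toward 9, and prolonged methoxide treatment may eliminate the 3-hydroxyl through the dienolate. The fallback sets out from 8 and returns at 11; it does the isomerization at the aldehyde stage, where the conjugated isomer is strongly favoured. iBu2AlH reduces 8 to (1R,2R,4R)-4-(hydroxymethyl)-3,3,5-trimethylcyclohex-5-ene-1,2-diol F6. TEMPO/PhI(OAc)2 (primary-selective) gives (1R,4R,5R)-4,5-dihydroxy-2,6,6-trimethylcyclohex-2-ene-1-carbaldehyde F7. Brief DBU treatment at 0 °C conjugates F7 to 11, which is then used in the Wittig reaction of step 8.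

Step 12 (mono-sulfation). The outcome is statistical (tetrol, mono- and bis-sulfate) and polyene may be lost while charged species are separated. The fallback sets out from 14 and returns at 18; it differentiates the two ends before the chain is complete. The ylide from 14 (1 equiv) and 15 (3 equiv) give the mono-olefination product (2R,3R)-2,3-dihydroxy-12'-apo-β-caroten-12'-al F8. Separately, SO3·pyridine sulfates the unhindered 3-hydroxyl of 14 to the inner salt [(2E,4E)-5-[(4R,5R)-5-hydroxy-2,6,6-trimethyl-4-(sulfonatooxy)cyclohex-1-en-1-yl]-3-methylpenta-2,4-dien-1-yl]triphenylphosphonium F9. Wittig reaction of F9 with F8 (NaOMe, then thermal Z to E equilibration and protonation) gives 18 with the sulfate on one ring only.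

Further compounds

F1 | step 5 | (2E,5R)-5-[(2S)-3,3-dimethyloxiran-2-yl]-3-methylpent-2-ene-1,5-diol | `OC/C=C(\C)C[C@@H](O)[C@@H]1OC1(C)C`
F2 | step 5 | bis{(2E,5R)-5-[(2S)-3,3-dimethyloxiran-2-yl]-5-hydroxy-3-methylpent-2-en-1-yl} carbonate | `O=C(OC/C=C(\C)C[C@@H](O)[C@@H]1OC1(C)C)OC/C=C(\C)C[C@@H](O)[C@@H]1OC1(C)C`
F3 | step 5 | bis{[(1R,3R,4R)-3,4-dihydroxy-2,2-dimethyl-6-methylidenecyclohexyl]methyl} carbonate | `O=C(OC[C@@H]1C(=C)C[C@@H](O)[C@H](O)C1(C)C)OC[C@@H]1C(=C)C[C@@H](O)[C@H](O)C1(C)C`
F4 | step 5 | (1R,2R,4R)-4-(hydroxymethyl)-3,3-dimethyl-5-methylidenecyclohexane-1,2-diol | `OC[C@@H]1C(=C)C[C@@H](O)[C@H](O)C1(C)C`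
F5 | step 5 | (1R,3R,4R)-3,4-dihydroxy-2,2-dimethyl-6-methylidenecyclohexane-1-carbaldehyde | `O=C[C@@H]1C(=C)C[C@@H](O)[C@H](O)C1(C)C`
F6 | step 6 | (1R,2R,4R)-4-(hydroxymethyl)-3,3,5-trimethylcyclohex-5-ene-1,2-diol | `OC[C@@H]1C(C)=C[C@@H](O)[C@H](O)C1(C)C`
F7 | step 6 | (1R,4R,5R)-4,5-dihydroxy-2,6,6-trimethylcyclohex-2-ene-1-carbaldehyde | `O=C[C@@H]1C(C)=C[C@@H](O)[C@H](O)C1(C)C`
F8 | step 12 | (2R,3R)-2,3-dihydroxy-12'-apo-β-caroten-12'-al | `O=C/C(C)=C/C=C/C=C(C)/C=C/C=C(C)/C=C/C1=C(C)C[C@@H](O)[C@H](O)C1(C)C`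
F9 | step 12 | [(2E,4E)-5-[(4R,5R)-5-hydroxy-2,6,6-trimethyl-4-(sulfonatooxy)cyclohex-1-en-1-yl]-3-methylpenta-2,4-dien-1-yl]triphenylphosphonium (inner salt) | `C(/C=C(C)/C=C/C1=C(C)C[C@@H](OS(=O)(=O)[O-])[C@H](O)C1(C)C)[P+](c1ccccc1)(c1ccccc1)c1ccccc1`
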